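**Retrosynthetic overview**

1. The strategy rests on C8, the secondary allylic carbinol (acetylated last) on C7 of the ring-cis trisubstituted C6=C7 alkene in the ten-membered carbocycle C1–C10. This is the retron of a (Z)-alkenyl iodide adding to an aldehyde, so C7–C8 is cut (Nozaki–Hiyama–Kishi) with the five-membered methylene lactone (O, C1, C10, C11, C12) already in place.
2. The seco iodo-aldehyde is cut at C1–C10: a syn, enantioselective allylboration of a C1 enal (fragment A: C1–C7, C14, C15) with a 2-(methoxycarbonyl)allylboronate (fragment B: C8–C13), followed by lactonisation, gives the cis lactone.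
3. Fragment A: syn carbocupration of a 4-silyloxybut-2-ynoate fixes the ring-trans C2=C3 geometry; ozonolysis and Stork–Zhao olefination install the (Z)-C7 iodide.
4. Fragment B: Morita–Baylis–Hillman adduct of methyl acrylate and 3,3-dimethoxypropanal, then SN2′ borylation.
5. Ring order: five-membered lactone first (step 11), ten-membered carbocycle last (step 14).

Key step: step 14

Numbering used throughout: C1 (lactone O–CH), C2=C3 (C3 bears C15H2–O), C4, C5, C6=C7 (C7 bears the C14 methyl), C8 (CH–O), C9, C10 (ring-fusion CH), C11 (bears the C13 methylene), C12 (lactone C=O).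

Assumption on step 11: the (S)-phosphoric acid is taken to send the allyl group to the Si face of the aldehyde, as the mirror image of the usual Re-face preference of the (R)-acid; if a model enal shows the opposite sense, the (R)-acid is used with no other change.

Assumption on supply: compounds 1, 3 (as a THF solution), 11 and 13 are taken as catalogue chemicals.

**Route**

Step 1
Reactants: 1 methyl 4-hydroxybut-2-ynoate
Product: 2 methyl 4-{[tert-butyl(dimethyl)silyl]oxy}but-2-ynoate
Conditions: TBSCl, imidazole, CH2Cl2, 0 °C → rt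
Reagents that add atoms: tert-butyldimethylsilyl chloride, CC(C)(C)[Si](C)(C)Cl
Why: Imidazole-promoted O-silylation of the primary propargylic alcohol is fast and leaves the ynoate untouched, and the silyl ether later keeps the C15 oxygen, cis to the C1 ester, from closing to a butenolide.

Step 2
Reactants: 2 methyl 4-{[tert-butyl(dimethyl)silyl]oxy}but-2-ynoate; 3 but-3-en-1-ylmagnesium bromide
Product: 5 methyl (2Z)-3-({[tert-butyl(dimethyl)silyl]oxy}methyl)hepta-2,6-dienoate, via alkenylcopper adduct 4 (not isolated)
Conditions: CuBr·SMe2 (1.3 equiv), THF, −40 °C; 2, −78 °C; aq. NH4Cl at −78 °C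
Reagents that add atoms: none
Why: Syn carbocupration (conjugate addition of the organocopper reagent to the ynoate) puts the butenyl group on C3 and copper on C2 on the same side, and protonation of the configurationally stable alkenylcopper 4 at −78 °C with retention leaves the C1 ester cis to C15, which is the ring-trans C2=C3 geometry of the target.

Step 3
Reactants: 5 methyl (2Z)-3-({[tert-butyl(dimethyl)silyl]oxy}methyl)hepta-2,6-dienoate
Product: 7 methyl (2Z)-3-({[tert-butyl(dimethyl)silyl]oxy}methyl)-6-oxohex-2-enoate, via ozonide 6 (not isolated)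
Conditions: O3, CH2Cl2, −78 °C, Sudan red 7B end point; PPh3, −78 °C → rt
Reagents that add atoms: ozone, [O-][O+]=O
Why: Ozonolysis with reductive work-up cleaves only the electron-rich monosubstituted terminal alkene, because the ester-conjugated trisubstituted C2=C3 bond reacts far more slowly and the dye end point stops the gas at one equivalent.

Step 4
Reactants: 7 methyl (2Z)-3-({[tert-butyl(dimethyl)silyl]oxy}methyl)-6-oxohex-2-enoate
Product: 8 methyl (2Z,6Z)-3-({[tert-butyl(dimethyl)silyl]oxy}methyl)-7-iodoocta-2,6-dienoate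
Conditions: EtPPh3I, n-BuLi, THF, rt; I2, −78 °C; NaN(SiMe3)2, −20 °C; 7, −78 → −20 °C
Reagents that add atoms: ethyltriphenylphosphonium iodide, CC[P+](c1ccccc1)(c1ccccc1)c1ccccc1.[I-]; iodine, II
Why: Stork–Zhao olefination (Wittig reaction of the α-iodo ylide) should give the 2-iodoalk-2-ene with iodine cis to the chain under kinetic control, and the cold conditions without excess base leave the enoate geometry and the silyl ether alone.

Step 5
Reactants: 8 methyl (2Z,6Z)-3-({[tert-butyl(dimethyl)silyl]oxy}methyl)-7-iodoocta-2,6-dienoate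
Product: 9 (2Z,6Z)-3-({[tert-butyl(dimethyl)silyl]oxy}methyl)-7-iodoocta-2,6-dien-1-ol
Conditions: i-Bu2AlH (2.2 equiv), CH2Cl2, −78 °C; aq. potassium sodium tartrate
Reagents that add atoms: none
Why: i-Bu2AlH reduces the conjugated methyl ester by 1,2-hydride delivery to the allylic alcohol without touching the alkenyl iodide or either alkene geometry, and the cold tartrate work-up avoids a 1,5 silyl shift between the two cis CH2O groups.

Step 6
Reactants: 9 (2Z,6Z)-3-({[tert-butyl(dimethyl)silyl]oxy}methyl)-7-iodoocta-2,6-dien-1-ol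
Product: 10 (2Z,6Z)-3-({[tert-butyl(dimethyl)silyl]oxy}methyl)-7-iodoocta-2,6-dienal (fragment A)
Conditions: Dess–Martin periodinane, NaHCO3, CH2Cl2, 0 °C
Reagents that add atoms: none
Why: Dess–Martin oxidation under bicarbonate buffer converts the primary allylic alcohol to the enal under neutral conditions that should neither isomerise the Z C2=C3 bond nor cleave the silyl ether.

Step 7
Reactants: 11 methyl 3,3-dimethoxypropanoate
Product: 12 3,3-dimethoxypropanal
Conditions: i-Bu2AlH (1.05 equiv), CH2Cl2, −78 °C; aq. potassium sodium tartrate; used crude at once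
Reagents that add atoms: none
Why: Partial reduction of a methyl ester with one equivalent of i-Bu2AlH at −78 °C stops at the aldehyde oxidation level while the acetal is inert to hydride.

Step 8
Reactants: 12 3,3-dimethoxypropanal; 13 methyl acrylate
Product: 14 methyl 3-hydroxy-5,5-dimethoxy-2-methylidenepentanoate (racemic)
Conditions: DABCO (1 equiv), 1,4-dioxane–H2O (1:1), rt
Reagents that add atoms: none
Why: In the Morita–Baylis–Hillman reaction DABCO adds to the acrylate and the resulting enolate attacks the aldehyde, the aqueous medium giving a rate that should outrun loss of methanol from the β,β-dialkoxy aldehyde, and the new carbinol centre is racemic and is destroyed in step 10.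

Step 9
Reactants: 14 methyl 3-hydroxy-5,5-dimethoxy-2-methylidenepentanoate
Product: 15 methyl 3-(acetyloxy)-5,5-dimethoxy-2-methylidenepentanoate (racemic)
Conditions: Ac2O, Et3N, DMAP (cat.), CH2Cl2, 0 °C
Reagents that add atoms: acetic anhydride, CC(=O)OC(C)=O
Why: DMAP-catalysed acetylation turns the allylic hydroxyl into the leaving group needed for the SN2′ borylation.

Step 10
Reactants: 15 methyl 3-(acetyloxy)-5,5-dimethoxy-2-methylidenepentanoate
Product: 16 methyl (2E)-5,5-dimethoxy-2-[(4,4,5,5-tetramethyl-1,3,2-dioxaborolan-2-yl)methyl]pent-2-enoate (fragment B)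
Conditions: B2pin2, CuCl, LiCl, KOAc, DMF, rt
Reagents that add atoms: bis(pinacolato)diboron, CC1(C)OB(OC1(C)C)B1OC(C)(C)C(C)(C)O1
Why: Copper-mediated conjugate borylation of the acrylate followed by loss of acetate (overall SN2′) moves the double bond to C10=C11 and should give the isomer usual for ester-bearing Morita–Baylis–Hillman acetates, with the C9 chain trans to the ester and cis to CH2B, which is the geometry a chair allylboration turns into the syn adduct.

Step 11
Reactants: 10 (2Z,6Z)-3-({[tert-butyl(dimethyl)silyl]oxy}methyl)-7-iodoocta-2,6-dienal; 16 methyl (2E)-5,5-dimethoxy-2-[(4,4,5,5-tetramethyl-1,3,2-dioxaborolan-2-yl)methyl]pent-2-enoate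
Product: 18 (4R,5R)-5-[(1Z,5Z)-2-({[tert-butyl(dimethyl)silyl]oxy}methyl)-6-iodohepta-1,5-dien-1-yl]-4-(2,2-dimethoxyethyl)-3-methylideneoxolan-2-one, via O-boryl hydroxy ester 17 (not isolated)
Conditions: (S)-TRIP [(S)-3,3′-bis(2,4,6-triisopropylphenyl)-1,1′-binaphthyl-2,2′-diyl hydrogen phosphate] (10 mol%), 4 Å MS, toluene, −20 °C → rt; then PPTS (20 mol%), 40 °C
Reagents that add atoms: none
Why: This is a chiral phosphoric acid-catalysed allylboration, a Brønsted acid-accelerated addition of a 2-(alkoxycarbonyl)allylboronate through a closed six-membered chair transition state, in which the C9 chain cis to CH2B sits axial and the alkenyl group of the aldehyde equatorial so that C1–C10 forms syn (the cis lactone once the boron-bound alkoxide of 17 closes onto the methyl ester), while the (S)-acid, bound to a boronate oxygen and to the formyl hydrogen, should direct C10 to the Si face of the aldehyde and thereby set 1R and 10R.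

Step 12
Reactants: 18 (4R,5R)-5-[(1Z,5Z)-2-({[tert-butyl(dimethyl)silyl]oxy}methyl)-6-iodohepta-1,5-dien-1-yl]-4-(2,2-dimethoxyethyl)-3-methylideneoxolan-2-one
Product: 19 (4R,5R)-5-[(1Z,5Z)-2-(hydroxymethyl)-6-iodohepta-1,5-dien-1-yl]-3-methylidene-4-(2-oxoethyl)oxolan-2-one
Conditions: AcOH–THF–H2O (3:1:1), 35 °C
Reagents that add atoms: water, O
Why: Acid-catalysed hydrolysis in aqueous acetic acid removes the dimethyl acetal and the primary silyl ether in one operation under conditions too mild to ionise the allylic lactone C1–O bond or to hydrate the methylene lactone.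

Step 13
Reactants: 19 (4R,5R)-5-[(1Z,5Z)-2-(hydroxymethyl)-6-iodohepta-1,5-dien-1-yl]-3-methylidene-4-(2-oxoethyl)oxolan-2-one
Product: 20 (4R,5R)-5-{(1Z,5Z)-6-iodo-2-[(3-methylbutanoyloxy)methyl]hepta-1,5-dien-1-yl}-3-methylidene-4-(2-oxoethyl)oxolan-2-one (seco iodo-aldehyde)
Conditions: isovaleryl chloride (1.2 equiv), pyridine, CH2Cl2, 0 °C
Reagents that add atoms: isovaleryl chloride, CC(C)CC(Cl)=O
Why: O-Acylation of the primary allylic alcohol by the acid chloride and pyridine is fast at 0 °C and chemoselective, since the aldehyde and the Michael acceptor are inert when no nucleophilic catalyst is present.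

Step 14
Reactants: 20 (4R,5R)-5-{(1Z,5Z)-6-iodo-2-[(3-methylbutanoyloxy)methyl]hepta-1,5-dien-1-yl}-3-methylidene-4-(2-oxoethyl)oxolan-2-one
Product: 23 [(3aR,5S,6Z,10Z,11aR)-5-hydroxy-6-methyl-3-methylidene-2-oxo-2,3,3a,4,5,8,9,11a-octahydrocyclodeca[b]furan-10-yl]methyl 3-methylbutanoate (route numbering 1R,8S,10R), via alkenylchromium 21 (not isolated), via chromium alkoxide 22 (not isolated)
Conditions: CrCl2 (8 equiv), NiCl2 (0.1 equiv), degassed DMSO, rt, 20 added over 12 h to a final 0.002 M; aq. work-up
Reagents that add atoms: none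
Why: Zerovalent nickel, formed from NiCl2 by CrCl2, inserts into the C7–I bond with retention of the Z geometry and passes the alkenyl group to trivalent chromium (21), which adds to the C8 aldehyde to give alkoxide 22, hydrolysed on work-up. The closest known reaction type is the intramolecular Nozaki–Hiyama–Kishi coupling of alkenyl iodides with aldehydes that is used to close medium and large carbocycles. The ten-membered carbocycle C1–C10 closes in a 10-exo-trig mode, the cis-fused lactone and the ring-trans C2=C3 unit holding C1–C4 and C9–C10 in a turn that brings C8 within reach of C7. C8, the only new stereocentre, is set under substrate control by C10: 1,3-allylic strain keeps the C8–H in the plane of C6=C7 toward C5, so oxygen and C9 take opposite faces of that alkene, and the fold imposed by the cis lactone decides which face C9 takes; addition to the Re face of the aldehyde gives the required 8S. The step needs chemoselectivity for the aldehyde over the methylene lactone, both esters and the olefins, which the oxophilic, non-basic alkenylchromium secures, the NiCl2 loading being kept low so that nickel-mediated conjugate addition to C13 cannot compete. It also needs ring closure to outrun oligomerisation, which slow addition into a dilute, large excess of CrCl2 secures.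

Step 15
Reactants: 23 [(3aR,5S,6Z,10Z,11aR)-5-hydroxy-6-methyl-3-methylidene-2-oxo-2,3,3a,4,5,8,9,11a-octahydrocyclodeca[b]furan-10-yl]methyl 3-methylbutanoate
Product: 24 [(3aR,5S,6Z,10Z,11aR)-5-(acetyloxy)-6-methyl-3-methylidene-2-oxo-2,3,3a,4,5,8,9,11a-octahydrocyclodeca[b]furan-10-yl]methyl 3-methylbutanoate (CNP0398030.1)
Conditions: Ac2O, pyridine, DMAP (cat.), CH2Cl2, 0 °C → rt
Reagents that add atoms: acetic anhydride, CC(=O)OC(C)=O
Why: O-Acetylation of the secondary allylic C8 hydroxyl proceeds with retention at C8 and leaves both esters and the lactone intact.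

**Compound list**

1 | methyl 4-hydroxybut-2-ynoate | COC(=O)C#CCO | starting material
2 | methyl 4-{[tert-butyl(dimethyl)silyl]oxy}but-2-ynoate | COC(=O)C#CCO[Si](C)(C)C(C)(C)C | intermediate
3 | but-3-en-1-ylmagnesium bromide | C=CCC[Mg]Br | starting material
4 | alkenylcopper adduct: methyl 3-({[tert-butyl(dimethyl)silyl]oxy}methyl)-2-cupriohepta-2,6-dienoate, copper cis to the butenyl group | COC(=O)/C([Cu])=C(\CO[Si](C)(C)C(C)(C)C)CCC=C | intermediate
5 | methyl (2Z)-3-({[tert-butyl(dimethyl)silyl]oxy}methyl)hepta-2,6-dienoate | COC(=O)/C=C(\CO[Si](C)(C)C(C)(C)C)CCC=C | intermediate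
6 | ozonide: methyl (2Z)-3-({[tert-butyl(dimethyl)silyl]oxy}methyl)-5-(1,2,4-trioxolan-3-yl)pent-2-enoate | COC(=O)/C=C(\CO[Si](C)(C)C(C)(C)C)CCC1OCOO1 | intermediate
7 | methyl (2Z)-3-({[tert-butyl(dimethyl)silyl]oxy}methyl)-6-oxohex-2-enoate | COC(=O)/C=C(\CO[Si](C)(C)C(C)(C)C)CCC=O | intermediate
8 | methyl (2Z,6Z)-3-({[tert-butyl(dimethyl)silyl]oxy}methyl)-7-iodoocta-2,6-dienoate | COC(=O)/C=C(\CO[Si](C)(C)C(C)(C)C)CC/C=C(/C)I | intermediate
9 | (2Z,6Z)-3-({[tert-butyl(dimethyl)silyl]oxy}methyl)-7-iodoocta-2,6-dien-1-ol | OC/C=C(\CO[Si](C)(C)C(C)(C)C)CC/C=C(/C)I | intermediate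
10 | (2Z,6Z)-3-({[tert-butyl(dimethyl)silyl]oxy}methyl)-7-iodoocta-2,6-dienal | O=C/C=C(\CO[Si](C)(C)C(C)(C)C)CC/C=C(/C)I | intermediate
11 | methyl 3,3-dimethoxypropanoate | COC(=O)CC(OC)OC | starting material
12 | 3,3-dimethoxypropanal | O=CCC(OC)OC | intermediate
13 | methyl acrylate | C=CC(=O)OC | starting material
14 | methyl 3-hydroxy-5,5-dimethoxy-2-methylidenepentanoate (racemic) | C=C(C(=O)OC)C(O)CC(OC)OC | intermediate
15 | methyl 3-(acetyloxy)-5,5-dimethoxy-2-methylidenepentanoate (racemic) | C=C(C(=O)OC)C(OC(C)=O)CC(OC)OC | intermediate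
16 | methyl (2E)-5,5-dimethoxy-2-[(4,4,5,5-tetramethyl-1,3,2-dioxaborolan-2-yl)methyl]pent-2-enoate | COC(=O)/C(CB1OC(C)(C)C(C)(C)O1)=C/CC(OC)OC | intermediate
17 | O-boryl hydroxy ester: syn adduct (1R,10R), methyl ester with the C1 oxygen bound to the pinacolboryl group | C=C(C(=O)OC)[C@@H](CC(OC)OC)[C@H](OB1OC(C)(C)C(C)(C)O1)/C=C(\CO[Si](C)(C)C(C)(C)C)CC/C=C(/C)I | intermediate
18 | (4R,5R)-5-[(1Z,5Z)-2-({[tert-butyl(dimethyl)silyl]oxy}methyl)-6-iodohepta-1,5-dien-1-yl]-4-(2,2-dimethoxyethyl)-3-methylideneoxolan-2-one | C=C1C(=O)O[C@H](/C=C(\CO[Si](C)(C)C(C)(C)C)CC/C=C(/C)I)[C@@H]1CC(OC)OC | intermediate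
19 | (4R,5R)-5-[(1Z,5Z)-2-(hydroxymethyl)-6-iodohepta-1,5-dien-1-yl]-3-methylidene-4-(2-oxoethyl)oxolan-2-one | C=C1C(=O)O[C@H](/C=C(\CO)CC/C=C(/C)I)[C@@H]1CC=O | intermediate
20 | (4R,5R)-5-{(1Z,5Z)-6-iodo-2-[(3-methylbutanoyloxy)methyl]hepta-1,5-dien-1-yl}-3-methylidene-4-(2-oxoethyl)oxolan-2-one | C=C1C(=O)O[C@H](/C=C(\COC(=O)CC(C)C)CC/C=C(/C)I)[C@@H]1CC=O | intermediate
21 | alkenylchromium: C7 dichlorochromium derivative of 20, geometry retained | C=C1C(=O)O[C@H](/C=C(\COC(=O)CC(C)C)CC/C=C(/C)[Cr](Cl)Cl)[C@@H]1CC=O | intermediate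
22 | chromium alkoxide: C8 O-dichlorochromium derivative of 23 | C=C1C(=O)O[C@@H]2/C=C(\COC(=O)CC(C)C)CC/C=C(/C)[C@@H](O[Cr](Cl)Cl)C[C@H]12 | intermediate
23 | [(3aR,5S,6Z,10Z,11aR)-5-hydroxy-6-methyl-3-methylidene-2-oxo-2,3,3a,4,5,8,9,11a-octahydrocyclodeca[b]furan-10-yl]methyl 3-methylbutanoate | C=C1C(=O)O[C@@H]2/C=C(\COC(=O)CC(C)C)CC/C=C(/C)[C@@H](O)C[C@H]12 | intermediate
24 | [(3aR,5S,6Z,10Z,11aR)-5-(acetyloxy)-6-methyl-3-methylidene-2-oxo-2,3,3a,4,5,8,9,11a-octahydrocyclodeca[b]furan-10-yl]methyl 3-methylbutanoate | C=C1C(=O)O[C@@H]2/C=C(\COC(=O)CC(C)C)CC/C=C(/C)[C@@H](OC(C)=O)C[C@H]12 | target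

**Step count and risks**

Total step count: 15. Longest linear sequence: 11 steps (steps 1–6, then 11–15); fragment B takes 4 steps (7–10).

Steps most likely to fail:

Step 14. The ring closure may show poor facial selectivity at C8, because the bias comes only from the lactone fold, and slow closure would give intermolecular coupling more room. Fallback: the cyclisation is still run from 20; if the alkenylchromium prefers the other aldehyde face, the product is the C8 epimer, [(3aR,5R,6Z,10Z,11aR)-5-hydroxy-6-methyl-3-methylidene-2-oxo-2,3,3a,4,5,8,9,11a-octahydrocyclodeca[b]furan-10-yl]methyl 3-methylbutanoate F1. It is not acetylated with the anhydride but treated with acetic acid, PPh3 and diisopropyl azodicarboxylate in THF at 0 °C (Mitsunobu reaction). Displacement of the activated C8 oxygen by acetate with inversion should give the 8S acetate and comes back to the route at 24.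

Step 11. The ester-deactivated boronate may add too slowly at the temperature at which the acid still tells the aldehyde faces apart, so that uncatalysed addition erodes the enantioselectivity. Fallback: stereocontrol is moved from the catalyst to an ester auxiliary on the allylboronate. The fallback sets out from 12:
- 8-Phenylmenthyl prop-2-enoate F2 is made from the commercial alcohol with acryloyl chloride and Et3N, using the enantiomer that leads to the (1R,10R) adduct F6.
- Morita–Baylis–Hillman reaction of 12 with F2 under the conditions of step 8 gives the 8-phenylmenthyl 3-hydroxy-5,5-dimethoxy-2-methylidenepentanoate F3.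
- Acetylation as in step 9 gives the acetate F4, and borylation as in step 10 gives the 8-phenylmenthyl (2E)-allylboronate F5.
- Sc(OTf)3-catalysed addition of F5 to 10 in CH2Cl2 at −78 °C goes through the same chair, so it is still syn; the phenyl group of the auxiliary covers one face of the allyl unit. This gives the O-boryl 8-phenylmenthyl ester F6.
- Lactonisation with TsOH expels the auxiliary alcohol and comes back to the route at 18.
- The auxiliary enantiomer that delivers (4R,5R)-18 is identified in advance by a trial run of this sequence.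

Step 8. Base-induced loss of methanol from the β,β-dialkoxy aldehyde 12 may outrun the slow amine-catalysed coupling. Fallback: the fallback sets out from 12 and replaces the amine catalysis by a vinylalumination. Hydroalumination of methyl propiolate with i-Bu2AlH and N-methylmorpholine N-oxide in THF at 0 °C gives methyl 2-[bis(2-methylpropyl)alumanyl]prop-2-enoate F7. Its 1,2-addition to 12 gives the same hydroxy ester after work-up with aq. NH4Cl and comes back to the route at 14.

Further compounds
F1 | step 14 | [(3aR,5R,6Z,10Z,11aR)-5-hydroxy-6-methyl-3-methylidene-2-oxo-2,3,3a,4,5,8,9,11a-octahydrocyclodeca[b]furan-10-yl]methyl 3-methylbutanoate (C8 epimer of 23) | C=C1C(=O)O[C@@H]2/C=C(\COC(=O)CC(C)C)CC/C=C(/C)[C@H](O)C[C@H]12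
F2 | step 11 | 8-phenylmenthyl prop-2-enoate (one enantiomer; configuration of the auxiliary not encoded in the SMILES of F2–F6) | CC(C)(c1ccccc1)C1CCC(C)CC1OC(=O)C=C
F3 | step 11 | 8-phenylmenthyl 3-hydroxy-5,5-dimethoxy-2-methylidenepentanoate (carbinol epimers) | CC(C)(c1ccccc1)C1CCC(C)CC1OC(=O)C(=C)C(O)CC(OC)OC
F4 | step 11 | 8-phenylmenthyl 3-(acetyloxy)-5,5-dimethoxy-2-methylidenepentanoate (carbinol epimers) | CC(C)(c1ccccc1)C1CCC(C)CC1OC(=O)C(=C)C(OC(C)=O)CC(OC)OC
F5 | step 11 | 8-phenylmenthyl (2E)-5,5-dimethoxy-2-[(4,4,5,5-tetramethyl-1,3,2-dioxaborolan-2-yl)methyl]pent-2-enoate | CC(C)(c1ccccc1)C1CCC(C)CC1OC(=O)/C(CB2OC(C)(C)C(C)(C)O2)=C/CC(OC)OC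
F6 | step 11 | O-boryl 8-phenylmenthyl ester: syn adduct (1R,10R) of F5 and 10 | CC(C)(c1ccccc1)C1CCC(C)CC1OC(=O)C(=C)[C@@H](CC(OC)OC)[C@H](OB2OC(C)(C)C(C)(C)O2)/C=C(\CO[Si](C)(C)C(C)(C)C)CC/C=C(/C)I
F7 | step 8 | methyl 2-[bis(2-methylpropyl)alumanyl]prop-2-enoate | C=C(C(=O)OC)[Al](CC(C)C)CC(C)C
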